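**Retrosynthetic overview**

1. The feruloyl ester at the C8 oxygen is disconnected last. It gives ferulic acid (phenol masked as acetate) and (4S,5S,7S,8S)-guai-1(10)-ene-8,11-diol.
2. The 8,11-diol goes back to the 11-hydroxy-8-ketone (carbinol-directed hydride delivery), then to the 7(11)-en-8-one (nucleophilic epoxidation, reductive C7–O cleavage). The C4–H goes back to a C4 tertiary alcohol (radical deoxygenation).
3. Key disconnection: the C1–C5 bond. The strategy rests on the ten-membered ring C1–C10 of germacrone, which already holds all fifteen carbons, the C8 carbonyl and the C7=C11 isopropylidene unit, and lacks only this transannular bond.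
4. Forming C1–C5 from the (4R,5R)-4,5-epoxide divides the macrocycle into the cyclopentane (C1–C5) and the cycloheptene (C1, C5–C10) in one event. No ring is formed before or after it.
5. The epoxide comes from achiral germacrone by asymmetric dioxirane epoxidation of C4=C5.

Key step: step 2

Assumption: the enantiomeric ring conformers of germacrone interconvert under the epoxidation conditions, and the D-fructose-derived ketone shows the facial sense it shows with open-chain trans-trisubstituted alkenes (R,R); if the sense is reversed in the ring, the enantiomeric ketone is used instead.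

**Route**

Step 1
Reactants: 1 germacrone
Product: 2 (4R,5R)-germacrone 4,5-epoxide (trans-epoxide of the E C4=C5 alkene)
Conditions: 1,2:4,5-di-O-isopropylidene-β-D-erythro-2,3-hexodiulo-2,6-pyranose (D-fructose-derived Shi ketone, 0.3 equiv), Oxone (2KHSO5·KHSO4·K2SO4, 1.1 equiv KHSO5), K2CO3, Bu4NHSO4, MeCN–(MeO)2CH2 / aq. Na2B4O7–Na2(EDTA) buffer, pH 10.5, 0 °C
Reagents that add atoms: potassium peroxymonosulfate KHSO5, [K+].[O-]S(=O)(=O)OO
Why: Shi asymmetric epoxidation, in which the electrophilic chiral dioxirane should ignore the electron-poor C7=C11 enone alkene and prefer the trans-trisubstituted C4=C5 alkene over C1=C10 (deactivated by the β,γ-carbonyl, as expected for any electrophilic oxidant), its spiro transition state on the exposed outer face setting C4 and C5 as R,R by reagent control while the interconverting ring conformers of the achiral triene are funnelled into one enantiomer.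

Step 2
Reactants: 2 (4R,5R)-germacrone 4,5-epoxide
Product: 3 (4R,5R)-4-hydroxyguaia-1(10),7(11)-dien-8-one (4α-OH, 4β-CH3, 5α-H; hydroxyl cis to H5)
Conditions: p-toluenesulfonic acid (anhydrous, 0.1 equiv), CH2Cl2, 0 °C; NaHCO3 quench
Reagents that add atoms: none
Why: Protonation of the epoxide oxygen in the crown conformer of the ten-membered ring places the C1=C10 π bond anti to the C5–O bond, so C1 attacks C5 with inversion while C4 keeps its oxygen, and the tertiary C10 cation then loses H1 to give the tetrasubstituted C1=C10 alkene. The closest known reaction type is the acid-promoted transannular epoxide–alkene cyclisation of germacrane 4,5-epoxides to 4-hydroxyguai-1(10)-enes. The single new C1–C5 bond closes both rings: the cyclopentane (C1–C5) by attack that is exo with respect to the alkene and endo with respect to the epoxide, and the cycloheptene (C1, C5–C10) as the complementary transannular closure, endo with respect to the alkene. C5 is the only new stereocentre and is fixed by stereospecific backside opening of the (4R,5R)-epoxide, which puts H5 cis to the retained 4-hydroxyl; the centre is inverted in space but keeps the letter R because the incoming C1 ranks below C4. The step needs C1 and not C10 to bond, which the tertiary C10 cation (Markovnikov) and the short C1···C5 distance secure, attack at C4 being excluded because it would close a four-membered ring. It also needs proton loss toward C1 rather than C9 or C14, which is favoured as the Zaitsev outcome under a protic acid with a non-nucleophilic counter-ion and is kept from drifting into conjugation with C8=O by low temperature and the bicarbonate quench.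

Step 3
Reactants: 3 (4R,5R)-4-hydroxyguaia-1(10),7(11)-dien-8-one
Product: 4 methyl (4R,5R)-8-oxoguaia-1(10),7(11)-dien-4-yl oxalate
Conditions: ClCOCO2Me, pyridine, 4-(dimethylamino)pyridine (DMAP, cat.), CH2Cl2, 0 °C → rt
Reagents that add atoms: methyl chlorooxoacetate, COC(=O)C(=O)Cl
Why: Acylation of the tertiary alcohol by the highly electrophilic oxalyl half-ester chloride under nucleophilic catalysis installs the radical leaving group for a Barton-type deoxygenation without touching a stereocentre.

Step 4
Reactants: 4 methyl (4R,5R)-8-oxoguaia-1(10),7(11)-dien-4-yl oxalate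
Product: 5 (4S,5S)-guaia-1(10),7(11)-dien-8-one (4β-CH3, 4α-H, 5α-H)
Conditions: Bu3SnH (1.3 equiv, slow addition), 2,2'-azobis(isobutyronitrile) (AIBN, cat.), toluene, 100 °C
Reagents that add atoms: none
Why: Barton-type radical deoxygenation of a tertiary methyl oxalate, in which stannyl radical addition and C4–O scission give the planar tertiary C4 radical that should take hydrogen from Bu3SnH on the α face, cis to H5 and anti to the C6 branch on C5 (the usual anti attack on 2-substituted cyclopentyl radicals), so that H replaces the hydroxyl with retention (C4 becomes S), while the low stannane concentration spares the hindered tetrasubstituted enone.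

Step 5
Reactants: 5 (4S,5S)-guaia-1(10),7(11)-dien-8-one
Product: 6 (4S,5S)-7,11-epoxyguai-1(10)-en-8-one (spiro-oxirane; either or both C7 epimers)
Conditions: t-BuOOH (anhydrous, in decane), n-BuLi, THF, −78 °C → rt
Reagents that add atoms: tert-butyl hydroperoxide, CC(C)(C)OO
Why: Weitz–Scheffer nucleophilic epoxidation, in which the peroxide anion adds in conjugate fashion only to the electron-poor C7=C11 enone and leaves the electron-rich C1=C10 alkene alone, the weakly basic lithium peroxide in aprotic THF being chosen so that the β,γ-unsaturated ketone is not drawn into conjugation; the configuration of the new spiro centre C7 is immaterial because it is erased in step 6.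

Step 6
Reactants: 6 (4S,5S)-7,11-epoxyguai-1(10)-en-8-one
Product: 7 (4S,5S,7R)-11-hydroxyguai-1(10)-en-8-one (7α-H, side chain β)
Conditions: SmI2 (2.5 equiv), THF–MeOH, −90 °C; pH 7 buffer
Reagents that add atoms: none
Why: Two-electron SmI2 reduction of an α,β-epoxy ketone cleaves the C7–O bond next to the carbonyl to give the C11 alkoxide and the C7=C8 samarium enolate, which methanol should protonate on the less hindered α face (the face of H5), placing the hydroxyisopropyl group pseudo-equatorial and cis-1,3 to the C5–C4 bond, the epimer that is also expected to be the more stable one.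

Step 7
Reactants: 7 (4S,5S,7R)-11-hydroxyguai-1(10)-en-8-one
Product: 8 (4S,5S,7S,8S)-guai-1(10)-ene-8,11-diol (8α-OH, 8β-H)
Conditions: Me4N[BH(OAc)3], MeCN–AcOH (1:1), −30 → −20 °C
Reagents that add atoms: none
Why: Evans–Saksena hydroxyl-directed reduction, in which the C11 carbinol exchanges onto boron and delivers hydride intramolecularly to C8 on the β face that carries the C7 side chain, so the new C8–O bond is α and trans to the hydroxyisopropyl group (8S).

Step 8
Reactants: 9 ferulic acid
Product: 10 (E)-4-acetoxy-3-methoxycinnamic acid (4-O-acetylferulic acid)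
Conditions: Ac2O, pyridine, rt; aqueous HCl work-up
Reagents that add atoms: acetic anhydride, CC(=O)OC(C)=O
Why: O-Acetylation of the phenol masks the only competing nucleophile of the acyl donor and leaves the E alkene and the acid unchanged.

Step 9
Reactants: 10 (E)-4-acetoxy-3-methoxycinnamic acid
Product: 11 (E)-4-acetoxy-3-methoxycinnamoyl chloride (concentrated and used directly)
Conditions: (COCl)2, N,N-dimethylformamide (cat.), CH2Cl2, 0 °C → rt
Reagents that add atoms: oxalyl chloride, O=C(Cl)C(=O)Cl
Why: Vilsmeier-catalysed conversion of a carboxylic acid into its acid chloride, to which the aryl acetate and the cinnamoyl alkene are inert.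

Step 10
Reactants: 8 (4S,5S,7S,8S)-guai-1(10)-ene-8,11-diol; 11 (E)-4-acetoxy-3-methoxycinnamoyl chloride
Product: 12 (4S,5S,7S,8S)-11-hydroxyguai-1(10)-en-8-yl (E)-4-acetoxy-3-methoxycinnamate
Conditions: pyridine, 4-(dimethylamino)pyridine (DMAP, 0.2 equiv), CH2Cl2, 0 °C → rt
Reagents that add atoms: none
Why: DMAP-catalysed acylation (nucleophilic catalysis) should discriminate the secondary C8 hydroxyl from the tertiary C11 carbinol on steric grounds, and C8 keeps its configuration because its C–O bond is not broken.

Step 11
Reactants: 12 (4S,5S,7S,8S)-11-hydroxyguai-1(10)-en-8-yl (E)-4-acetoxy-3-methoxycinnamate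
Product: 13 (4S,5S,7S,8S)-11-hydroxyguai-1(10)-en-8-yl (E)-ferulate (CNP0241038.1)
Conditions: pyrrolidine, CH2Cl2, 0 °C → rt
Reagents that add atoms: none
Why: Chemoselective aminolysis of the activated aryl acetate by pyrrolidine releases the phenol while the hindered, conjugated secondary alkyl ferulate and the tertiary alcohol are left intact.

**Compound list**

1 | germacrone | O=C1C/C(C)=C/CC/C(C)=C/CC1=C(C)C | starting material
2 | (4R,5R)-germacrone 4,5-epoxide | O=C1C/C(C)=C/CC[C@@]2(C)O[C@@H]2CC1=C(C)C | intermediate
3 | (4R,5R)-4-hydroxyguaia-1(10),7(11)-dien-8-one | O=C1CC(C)=C2CC[C@@](C)(O)[C@@H]2CC1=C(C)C | intermediate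
4 | methyl (4R,5R)-8-oxoguaia-1(10),7(11)-dien-4-yl oxalate | O=C1CC(C)=C2CC[C@@](C)(OC(=O)C(=O)OC)[C@@H]2CC1=C(C)C | intermediate
5 | (4S,5S)-guaia-1(10),7(11)-dien-8-one | O=C1CC(C)=C2CC[C@H](C)[C@@H]2CC1=C(C)C | intermediate
6 | (4S,5S)-7,11-epoxyguai-1(10)-en-8-one (C7 epimers, C7 left undefined) | O=C1CC(C)=C2CC[C@H](C)[C@@H]2CC13OC3(C)C | intermediate
7 | (4S,5S,7R)-11-hydroxyguai-1(10)-en-8-one | O=C1CC(C)=C2CC[C@H](C)[C@@H]2C[C@@H]1C(C)(C)O | intermediate
8 | (4S,5S,7S,8S)-guai-1(10)-ene-8,11-diol | O[C@H]1CC(C)=C2CC[C@H](C)[C@@H]2C[C@@H]1C(C)(C)O | intermediate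
9 | ferulic acid | COc1cc(/C=C/C(=O)O)ccc1O | starting material
10 | (E)-4-acetoxy-3-methoxycinnamic acid | COc1cc(/C=C/C(=O)O)ccc1OC(C)=O | intermediate
11 | (E)-4-acetoxy-3-methoxycinnamoyl chloride | COc1cc(/C=C/C(=O)Cl)ccc1OC(C)=O | intermediate
12 | (4S,5S,7S,8S)-11-hydroxyguai-1(10)-en-8-yl (E)-4-acetoxy-3-methoxycinnamate | COc1cc(/C=C/C(=O)O[C@H]2CC(C)=C3CC[C@H](C)[C@@H]3C[C@@H]2C(C)(C)O)ccc1OC(C)=O | intermediate
13 | (4S,5S,7S,8S)-11-hydroxyguai-1(10)-en-8-yl (E)-ferulate | COc1cc(/C=C/C(=O)O[C@H]2CC(C)=C3CC[C@H](C)[C@@H]3C[C@@H]2C(C)(C)O)ccc1O | target

**Step count**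

Total step count: 11. Longest linear sequence: 9 steps (steps 1–7, 10 and 11, from germacrone).

**Steps most likely to fail**

Step 2. Proton loss from the C10 cation may be unselective (toward C9 into conjugation with the C8 carbonyl, or toward the C14 methyl), and the acid may move the β,γ-alkene into conjugation. The fallback sets out from 2. The cyclisation is run without regard to alkene position (p-toluenesulfonic acid, CH2Cl2, rt), and the crude alkene isomers are equilibrated with 1,8-diazabicyclo[5.4.0]undec-7-ene in CH2Cl2 to the thermodynamic cross-conjugated dienone, (1S,4R,5R)-4-hydroxyguaia-7(11),9-dien-8-one F1 (either C1 epimer serves, since C1 becomes trigonal again). F1 is then deconjugated: KOtBu (2.2 equiv, t-BuOH–THF, rt) forms the extended dienolate O–C8=C9–C10=C1, and a quench into cold aqueous AcOH protonates it kinetically at C9. This should give the β,γ-unsaturated ketone 3, where the route is rejoined.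

Step 4. Hydrogen-atom transfer to the planar C4 radical may show poor facial selectivity, and the stannane may reduce the enone in conjugate fashion. The fallback sets out from 3. Anti elimination with SOCl2 in pyridine at −20 °C cannot involve H5, which is syn to the leaving group, and should give (5S)-guaia-1(10),3,7(11)-trien-8-one F2 (any 4(15)-methylene isomer converges). Hydrogenation over rhodium on alumina (Rh/Al2O3, H2 1 atm, EtOAc) should then add both hydrogens to the trisubstituted C3=C4 alkene from the α face, anti to C6, while the two tetrasubstituted alkenes react far more slowly. This gives 5, where the route is rejoined.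

Step 1. Oxygen transfer may be insufficiently enantioselective or site-selective on the mobile ten-membered ring, and the basic medium may trigger transannular reactions of the epoxide. The fallback sets out from 1. Epoxidation with 3-chloroperoxybenzoic acid (1.0 equiv, NaHCO3, CH2Cl2, 0 °C) gives the racemic 4,5-epoxide, and preparative chromatography on a chiral stationary phase (cellulose tris(3,5-dimethylphenylcarbamate)) removes the unwanted enantiomer, (4S,5S)-germacrone 4,5-epoxide F3. The (4R,5R)-enantiomer 2 rejoins the route.

**Further compounds**

F1 | step 2 | (1S,4R,5R)-4-hydroxyguaia-7(11),9-dien-8-one | O=C1C=C(C)[C@H]2CC[C@@](C)(O)[C@@H]2CC1=C(C)C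
F2 | step 4 | (5S)-guaia-1(10),3,7(11)-trien-8-one | O=C1CC(C)=C2CC=C(C)[C@@H]2CC1=C(C)C
F3 | step 1 | (4S,5S)-germacrone 4,5-epoxide | O=C1C/C(C)=C/CC[C@]2(C)O[C@H]2CC1=C(C)C
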